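Ring A is cut back to a cyclobutenone: a Moore-type ring expansion forms the C4a–C5 bond and the whole benzene ring of the flavonol in one thermal operation. The feature used is the A-ring pattern C5–OH para to C8–OMe with C7–O between C6–H and C8, which maps onto the carbonyl, CH, C–OBn and C(OMe) carbons of a 3-benzyloxy-4-methoxycyclobutenone. The precursor carries this four-membered ring on C6 of a 2-aryl-3-SEM-oxy-4-pyranone, whose C5=C6 bond becomes C4a=C8a. It is assembled from pyromeconic acid (bromination, Suzuki coupling, C6 lithiation) and benzyl semisquarate; debenzylation, 7-O-prenylation and fluoride deprotection finish the synthesis.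

Key step: step 9

Assumption: the target has no stereocentre and is achiral, so no asymmetric step is needed; 9, 12, 13 and 15 are racemic and their stereocentres disappear along the route.

Design remarks:
- A 3-hydroxy-4-pyranone lies two hydrogens above the pyranone that an Achmatowicz rearrangement of a furyl carbinol delivers, so the pyranone core is taken from pyromeconic acid and arylated.
- C6 is metalated with a lithium amide free of magnesium salts, since Lewis-acidic magnesium on the pyranone carbonyl can divert the base to C5.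
- The B-ring phenol is masked as a TIPS ether, which should withstand aqueous phosphate, lithium amide and carbonate better than a TBS ether.

Step 1
Reactants: 1 3-hydroxy-4H-pyran-4-one (pyromeconic acid)
Product: 2 2-bromo-3-hydroxy-4H-pyran-4-one
Conditions: NBS, MeCN, 0 °C to rt
Reagents that add atoms: N-bromosuccinimide, O=C1CCC(=O)N1Br
Why: Electrophilic bromination of the enolic 3-hydroxy-γ-pyrone should occur at C2, the enol carbon next to the ring oxygen, as in the C6 halogenation of kojic acid and allomaltol.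

Step 2
Reactants: 2 2-bromo-3-hydroxy-4H-pyran-4-one
Product: 3 2-bromo-3-{[2-(trimethylsilyl)ethoxy]methoxy}-4H-pyran-4-one
Conditions: SEMCl, i-Pr2NEt, CH2Cl2, 0 °C to rt
Reagents that add atoms: 2-(trimethylsilyl)ethoxymethyl chloride, C[Si](C)(C)CCOCCl
Why: O-alkylation of the acidic enol hydroxyl with the chloromethyl ether (Williamson-type acetal formation) installs a group that tolerates lithium amides, heat, hydrogenolysis and carbonate and falls to fluoride.

Step 3
Reactants: 4 2-methoxy-4-(4,4,5,5-tetramethyl-1,3,2-dioxaborolan-2-yl)phenol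
Product: 5 [2-methoxy-4-(4,4,5,5-tetramethyl-1,3,2-dioxaborolan-2-yl)phenoxy]tri(propan-2-yl)silane
Conditions: TIPSCl, imidazole, DMF, rt
Reagents that add atoms: chlorotri(propan-2-yl)silane, CC(C)[Si](Cl)(C(C)C)C(C)C
Why: Imidazole-promoted O-silylation of the phenol is routine and leaves the pinacol boronate untouched.

Step 4
Reactants: 3 2-bromo-3-{[2-(trimethylsilyl)ethoxy]methoxy}-4H-pyran-4-one; 5 [2-methoxy-4-(4,4,5,5-tetramethyl-1,3,2-dioxaborolan-2-yl)phenoxy]tri(propan-2-yl)silane
Product: 6 2-[3-methoxy-4-(triisopropylsilyloxy)phenyl]-3-{[2-(trimethylsilyl)ethoxy]methoxy}-4H-pyran-4-one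
Conditions: Pd(dppf)Cl2 (cat.), K3PO4, 1,4-dioxane/H2O, 80 °C
Reagents that add atoms: none
Why: Suzuki–Miyaura coupling should be easy because the C2–Br bond is a vinylogous acyl bromide (β-bromo enone) that undergoes oxidative addition readily, and the electron-rich arylboronate transmetalates well.

Step 5
Reactants: 7 squaric acid (3,4-dihydroxycyclobut-3-ene-1,2-dione)
Product: 8 dibenzyl squarate (3,4-bis(benzyloxy)cyclobut-3-ene-1,2-dione)
Conditions: BnOH, toluene, reflux, azeotropic removal of water
Reagents that add atoms: benzyl alcohol, OCc1ccccc1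
Why: Squaric acid is a strong vinylogous acid that esterifies with alcohols under azeotropic dehydration without added catalyst (Fischer-type esterification).

Step 6
Reactants: 8 dibenzyl squarate (3,4-bis(benzyloxy)cyclobut-3-ene-1,2-dione)
Product: 10 3-(benzyloxy)cyclobut-3-ene-1,2-dione (benzyl semisquarate), via hydroxycyclobutenone 9 (not isolated)
Conditions: LiAlH(Ot-Bu)3, THF, −78 to −20 °C; then 6 M HCl, CH2Cl2, 0 °C
Reagents that add atoms: water, O
Why: The bulky hydride should add once to a squarate carbonyl (1,2-reduction), and acid then ionises the allylic carbinol 9, water adds at the benzyloxy-stabilised end of the cation and benzyl alcohol is expelled, the established reduction–allylic transposition route from squarate diesters to semisquarates.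

Step 7
Reactants: 6 2-[3-methoxy-4-(triisopropylsilyloxy)phenyl]-3-{[2-(trimethylsilyl)ethoxy]methoxy}-4H-pyran-4-one; 10 3-(benzyloxy)cyclobut-3-ene-1,2-dione (benzyl semisquarate)
Product: 12 racemic 3-(benzyloxy)-4-hydroxy-4-{6-[3-methoxy-4-(triisopropylsilyloxy)phenyl]-4-oxo-5-{[2-(trimethylsilyl)ethoxy]methoxy}-4H-pyran-2-yl}cyclobut-2-en-1-one, via 6-lithiopyranone 11 (not isolated)
Conditions: LiTMP (TMPH, n-BuLi), THF, −78 °C, 6 added to the base; then 10, −78 °C; aq NH4Cl at −78 °C
Reagents that add atoms: none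
Why: Deprotonative lithiation should take the C6–H next to the ring oxygen (as in C2 lithiation of chromones), and the organolithium then undergoes 1,2-addition to the more electrophilic carbonyl of 10, the one next to the benzyloxy-bearing carbon and not part of the vinylogous ester; the carbinol stereocentre forms without control and is erased in step 9.

Step 8
Reactants: 12 racemic 3-(benzyloxy)-4-hydroxy-4-{6-[3-methoxy-4-(triisopropylsilyloxy)phenyl]-4-oxo-5-{[2-(trimethylsilyl)ethoxy]methoxy}-4H-pyran-2-yl}cyclobut-2-en-1-one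
Product: 13 racemic 3-(benzyloxy)-4-methoxy-4-{6-[3-methoxy-4-(triisopropylsilyloxy)phenyl]-4-oxo-5-{[2-(trimethylsilyl)ethoxy]methoxy}-4H-pyran-2-yl}cyclobut-2-en-1-one
Conditions: MeI, Ag2O, MeCN, rt, dark
Reagents that add atoms: iodomethane, CI
Why: Silver oxide-mediated (Purdie) methylation etherifies the tertiary carbinol under near-neutral conditions, avoiding the strong base that would open or rearrange a 4-hydroxycyclobutenone.

Step 9
Reactants: 13 racemic 3-(benzyloxy)-4-methoxy-4-{6-[3-methoxy-4-(triisopropylsilyloxy)phenyl]-4-oxo-5-{[2-(trimethylsilyl)ethoxy]methoxy}-4H-pyran-2-yl}cyclobut-2-en-1-one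
Product: 16 7-(benzyloxy)-5-hydroxy-8-methoxy-2-[3-methoxy-4-(triisopropylsilyloxy)phenyl]-3-{[2-(trimethylsilyl)ethoxy]methoxy}-4H-chromen-4-one, via dienylketene 14 (not isolated), via cyclohexadienone 15 (not isolated)
Conditions: toluene (degassed, 0.02 M), 110 °C, Ar
Reagents that add atoms: none
Why: Heating should trigger conrotatory 4π electrocyclic opening of the cyclobutenone C1–C4 bond, in which the donor methoxy group turns outward so that the pyranonyl group ends up cis to the ketene in dienylketene 14. A thermal disrotatory 6π electrocyclisation then joins the electrophilic ketene carbon to the nucleophilic enol-ether β-carbon C5 of the pyranone (flavone C4a), giving cyclohexadienone 15, whose C4a–H lies between two carbonyls and enolises at once to the chelated C5 phenol. The closest known reaction is the Moore ring expansion of 4-alkenyl- and 4-(hetero)aryl-4-alkoxycyclobutenones to hydroquinone monoethers, applied here to the alkene of a γ-pyranone. The one new ring, the six-membered carbocycle A, closes in the 6π-electrocyclic mode through the C4a–C5 bond, and no stereocentre remains because the centre of 13 and the transient C4a centre of 15 are both lost. The step needs outward rotation of the methoxy group, which its donor character secures, and closure at a single site, which is guaranteed because C5 is the only carbon flanking the attachment carbon C6, the other neighbour being the ring oxygen. The pattern C5–OH, C6–H, C7–OBn, C8–OMe is fixed beforehand by the regiochemistry of step 7, and the neutral conditions should leave the SEM, TIPS and benzyl ethers untouched.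

Step 10
Reactants: 16 7-(benzyloxy)-5-hydroxy-8-methoxy-2-[3-methoxy-4-(triisopropylsilyloxy)phenyl]-3-{[2-(trimethylsilyl)ethoxy]methoxy}-4H-chromen-4-one
Product: 17 5,7-dihydroxy-8-methoxy-2-[3-methoxy-4-(triisopropylsilyloxy)phenyl]-3-{[2-(trimethylsilyl)ethoxy]methoxy}-4H-chromen-4-one
Conditions: H2 (1 atm), 10% Pd/C, EtOAc, rt
Reagents that add atoms: none
Why: Catalytic hydrogenolysis cleaves the aryl benzyl ether, while the silyl ether, the SEM acetal and the tetrasubstituted flavone C2=C3 bond are inert at ambient pressure.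

Step 11
Reactants: 17 5,7-dihydroxy-8-methoxy-2-[3-methoxy-4-(triisopropylsilyloxy)phenyl]-3-{[2-(trimethylsilyl)ethoxy]methoxy}-4H-chromen-4-one; 18 prenyl bromide (1-bromo-3-methylbut-2-ene)
Product: 19 5-hydroxy-8-methoxy-2-[3-methoxy-4-(triisopropylsilyloxy)phenyl]-7-[(3-methylbut-2-en-1-yl)oxy]-3-{[2-(trimethylsilyl)ethoxy]methoxy}-4H-chromen-4-one
Conditions: K2CO3, acetone, 40 °C
Reagents that add atoms: none
Why: Williamson etherification should be selective for the 7-OH, the only acidic and free phenol, because the 5-OH is locked in a hydrogen bond to the C4 carbonyl, and SN2 attack occurs at the primary carbon of the allylic bromide.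

Step 12
Reactants: 19 5-hydroxy-8-methoxy-2-[3-methoxy-4-(triisopropylsilyloxy)phenyl]-7-[(3-methylbut-2-en-1-yl)oxy]-3-{[2-(trimethylsilyl)ethoxy]methoxy}-4H-chromen-4-one
Product: 20 3,5-dihydroxy-2-(4-hydroxy-3-methoxyphenyl)-8-methoxy-7-[(3-methylbut-2-en-1-yl)oxy]-4H-chromen-4-one (target)
Conditions: TBAF, THF, 50 °C; aq NH4Cl
Reagents that add atoms: none
Why: Fluoride cleaves the aryl silyl ether and attacks the silicon of the SEM group, whose β-elimination and acetal fragmentation release the acidic 3-enol, while the allylic aryl ether is inert to fluoride (fluoride-induced desilylation and SEM fragmentation).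

Compound list
1 | 3-hydroxy-4H-pyran-4-one (pyromeconic acid) | O=c1ccocc1O | starting material
2 | 2-bromo-3-hydroxy-4H-pyran-4-one | O=c1ccoc(Br)c1O | intermediate
3 | 2-bromo-3-{[2-(trimethylsilyl)ethoxy]methoxy}-4H-pyran-4-one | O=c1ccoc(Br)c1OCOCC[Si](C)(C)C | intermediate
4 | 2-methoxy-4-(4,4,5,5-tetramethyl-1,3,2-dioxaborolan-2-yl)phenol | COc1cc(B2OC(C)(C)C(C)(C)O2)ccc1O | starting material
5 | [2-methoxy-4-(4,4,5,5-tetramethyl-1,3,2-dioxaborolan-2-yl)phenoxy]tri(propan-2-yl)silane | COc1cc(B2OC(C)(C)C(C)(C)O2)ccc1O[Si](C(C)C)(C(C)C)C(C)C | intermediate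
6 | 2-[3-methoxy-4-(triisopropylsilyloxy)phenyl]-3-{[2-(trimethylsilyl)ethoxy]methoxy}-4H-pyran-4-one | COc1cc(-c2occc(=O)c2OCOCC[Si](C)(C)C)ccc1O[Si](C(C)C)(C(C)C)C(C)C | intermediate
7 | squaric acid (3,4-dihydroxycyclobut-3-ene-1,2-dione) | OC1=C(O)C(=O)C1=O | starting material
8 | dibenzyl squarate (3,4-bis(benzyloxy)cyclobut-3-ene-1,2-dione) | O=C1C(=O)C(OCc2ccccc2)=C1OCc3ccccc3 | intermediate
9 | racemic 2,3-bis(benzyloxy)-4-hydroxycyclobut-2-en-1-one (not isolated) | O=C1C(OCc2ccccc2)=C(OCc3ccccc3)C1O | intermediate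
10 | 3-(benzyloxy)cyclobut-3-ene-1,2-dione (benzyl semisquarate) | O=C1C=C(OCc2ccccc2)C1=O | intermediate
11 | 6-lithio derivative of 6, lithium on the pyranone carbon next to the ring oxygen (not isolated) | COc1cc(-c2oc([Li])cc(=O)c2OCOCC[Si](C)(C)C)ccc1O[Si](C(C)C)(C(C)C)C(C)C | intermediate
12 | racemic 3-(benzyloxy)-4-hydroxy-4-{6-[3-methoxy-4-(triisopropylsilyloxy)phenyl]-4-oxo-5-{[2-(trimethylsilyl)ethoxy]methoxy}-4H-pyran-2-yl}cyclobut-2-en-1-one | COc1cc(-c2oc(C3(O)C(=O)C=C3OCc4ccccc4)cc(=O)c2OCOCC[Si](C)(C)C)ccc1O[Si](C(C)C)(C(C)C)C(C)C | intermediate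
13 | racemic 3-(benzyloxy)-4-methoxy-4-{6-[3-methoxy-4-(triisopropylsilyloxy)phenyl]-4-oxo-5-{[2-(trimethylsilyl)ethoxy]methoxy}-4H-pyran-2-yl}cyclobut-2-en-1-one | COc1cc(-c2oc(C3(OC)C(=O)C=C3OCc4ccccc4)cc(=O)c2OCOCC[Si](C)(C)C)ccc1O[Si](C(C)C)(C(C)C)C(C)C | intermediate
14 | 3-(benzyloxy)-4-methoxy-4-(pyranon-2-yl)buta-1,3-dien-1-one, pyranonyl group cis to the ketenyl carbon across the C3=C4 bond (not isolated) | COc1cc(-c2oc(/C(OC)=C(OCc3ccccc3)\C=C=O)cc(=O)c2OCOCC[Si](C)(C)C)ccc1O[Si](C(C)C)(C(C)C)C(C)C | intermediate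
15 | racemic 7-(benzyloxy)-8-methoxy-2-aryl-3-(SEM-oxy)-4aH-chromene-4,5-dione, the keto tautomer of 16 with C4a–H (not isolated) | COC1=C2OC(c3ccc(O[Si](C(C)C)(C(C)C)C(C)C)c(OC)c3)=C(OCOCC[Si](C)(C)C)C(=O)C2C(=O)C=C1OCc4ccccc4 | intermediate
16 | 7-(benzyloxy)-5-hydroxy-8-methoxy-2-[3-methoxy-4-(triisopropylsilyloxy)phenyl]-3-{[2-(trimethylsilyl)ethoxy]methoxy}-4H-chromen-4-one | COc1cc(-c2oc3c(OC)c(OCc4ccccc4)cc(O)c3c(=O)c2OCOCC[Si](C)(C)C)ccc1O[Si](C(C)C)(C(C)C)C(C)C | intermediate
17 | 5,7-dihydroxy-8-methoxy-2-[3-methoxy-4-(triisopropylsilyloxy)phenyl]-3-{[2-(trimethylsilyl)ethoxy]methoxy}-4H-chromen-4-one | COc1cc(-c2oc3c(OC)c(O)cc(O)c3c(=O)c2OCOCC[Si](C)(C)C)ccc1O[Si](C(C)C)(C(C)C)C(C)C | intermediate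
18 | prenyl bromide (1-bromo-3-methylbut-2-ene) | CC(C)=CCBr | starting material
19 | 5-hydroxy-8-methoxy-2-[3-methoxy-4-(triisopropylsilyloxy)phenyl]-7-[(3-methylbut-2-en-1-yl)oxy]-3-{[2-(trimethylsilyl)ethoxy]methoxy}-4H-chromen-4-one | COc1cc(-c2oc3c(OC)c(OCC=C(C)C)cc(O)c3c(=O)c2OCOCC[Si](C)(C)C)ccc1O[Si](C(C)C)(C(C)C)C(C)C | intermediate
20 | 3,5-dihydroxy-2-(4-hydroxy-3-methoxyphenyl)-8-methoxy-7-[(3-methylbut-2-en-1-yl)oxy]-4H-chromen-4-one | COc1cc(-c2oc3c(OC)c(OCC=C(C)C)cc(O)c3c(=O)c2O)ccc1O | target

Total step count: 12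
Longest linear sequence: 9 steps (steps 1, 2, 4, 7, 8, 9, 10, 11, 12)

Steps most likely to fail

1. Step 9. The ring opening may be slow or may turn the methoxy group inward, so that the ketene cannot reach C5 and is lost to dimerisation or to capture by adventitious nucleophiles before the 6π closure. The fallback sets out from carbinol 12 and skips step 8. Heating 12 in degassed toluene under argon uses the free hydroxyl, a stronger outward-rotating donor, in the known ring expansion of 4-hydroxycyclobutenones to hydroquinones. This should give 7-(benzyloxy)-5,8-dihydroxy-2-[3-methoxy-4-(triisopropylsilyloxy)phenyl]-3-{[2-(trimethylsilyl)ethoxy]methoxy}-4H-chromen-4-one F1. Kept under argon, it is methylated with MeI and K2CO3 in acetone only at the free 8-OH, since the 5-OH is chelated to the C4 carbonyl, and the route is rejoined at 16.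

2. Step 7. The lithiated pyranone may condense with unreacted pyranone or open its ring before the electrophile arrives, deprotonation may compete at C5, or the hard organolithium may attack the semisquarate unselectively. The fallback sets out from 6. Zincation with TMPZnCl·LiCl in THF at rt, selective for the carbon next to the ring oxygen when no magnesium salt is present, should give the room-temperature-stable [6-aryl-4-oxo-5-(SEM-oxy)-4H-pyran-2-yl]zinc chloride F2. Quenching with iodine gives 6-iodo-2-[3-methoxy-4-(triisopropylsilyloxy)phenyl]-3-{[2-(trimethylsilyl)ethoxy]methoxy}-4H-pyran-4-one F3, which is isolated. Iodine–magnesium exchange with i-PrMgCl·LiCl in THF at −40 °C then gives the milder [6-aryl-4-oxo-5-(SEM-oxy)-4H-pyran-2-yl]magnesium chloride F4, which is added to 10 at −40 °C and quenched with aq NH4Cl, rejoining the route at 12.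

3. Step 12. Fragmentation of the SEM acetal at the hindered, carbonyl-flanked 3-O position may stall, or the released formaldehyde may be recaptured by the electron-rich A-ring phenoxide under hot basic fluoride. The fallback sets out from 19 and separates the two deprotections. MgBr2·OEt2 in Et2O/MeNO2 at rt, with chelation between the C4 carbonyl and the acetal oxygens, cleaves the SEM acetal as a Lewis-acid acetal cleavage and should give 3,5-dihydroxy-8-methoxy-2-[3-methoxy-4-(triisopropylsilyloxy)phenyl]-7-[(3-methylbut-2-en-1-yl)oxy]-4H-chromen-4-one F5. The aryl silyl ether is then removed with TBAF/AcOH in THF at 0 °C, arriving at 20.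

Further compounds
F1 | step 9 | 7-(benzyloxy)-5,8-dihydroxy-2-[3-methoxy-4-(triisopropylsilyloxy)phenyl]-3-{[2-(trimethylsilyl)ethoxy]methoxy}-4H-chromen-4-one | COc1cc(-c2oc3c(O)c(OCc4ccccc4)cc(O)c3c(=O)c2OCOCC[Si](C)(C)C)ccc1O[Si](C(C)C)(C(C)C)C(C)C
F2 | step 7 | [6-aryl-4-oxo-5-(SEM-oxy)-4H-pyran-2-yl]zinc chloride (not isolated) | COc1cc(-c2oc([Zn]Cl)cc(=O)c2OCOCC[Si](C)(C)C)ccc1O[Si](C(C)C)(C(C)C)C(C)C
F3 | step 7 | 6-iodo-2-[3-methoxy-4-(triisopropylsilyloxy)phenyl]-3-{[2-(trimethylsilyl)ethoxy]methoxy}-4H-pyran-4-one | COc1cc(-c2oc(I)cc(=O)c2OCOCC[Si](C)(C)C)ccc1O[Si](C(C)C)(C(C)C)C(C)C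
F4 | step 7 | [6-aryl-4-oxo-5-(SEM-oxy)-4H-pyran-2-yl]magnesium chloride (not isolated) | COc1cc(-c2oc([Mg]Cl)cc(=O)c2OCOCC[Si](C)(C)C)ccc1O[Si](C(C)C)(C(C)C)C(C)C
F5 | step 12 | 3,5-dihydroxy-8-methoxy-2-[3-methoxy-4-(triisopropylsilyloxy)phenyl]-7-[(3-methylbut-2-en-1-yl)oxy]-4H-chromen-4-one | COc1cc(-c2oc3c(OC)c(OCC=C(C)C)cc(O)c3c(=O)c2O)ccc1O[Si](C(C)C)(C(C)C)C(C)C
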